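The route rests on disconnecting the C8–O8 bond at C8, the fully substituted benzylic carbinol carbon of the oxirane ring that carries ring A (the arene), O8 and the two oxygenated one-carbon arms C9 and C10. With C9 masked as vinyl, C8 becomes the aryl-bearing terminus of an allylpalladium unit. In one operation, a racemic 4-aryl-4-vinyl-1,3-dioxolan-2-one (phenol and C7 alcohol silylated) loses CO2 under zerovalent palladium and a chiral phosphoramidite, captures formaldehyde at O10 and closes a 1,3-dioxolane at C8, forming O10–CH2 and C8–O8 and fixing the only stereocentre. The methylene acetal then keeps C10 and O8 distinct from the vinyl-derived C9.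

Key step: step 7

Labels: thymol numbering is used (ring A = arene C1–C6; C7 = benzylic CH2 on C1; phenolic oxygen on C3; C8 on C4; C9 = oxirane CH2; C10 = acyloxymethyl carbon; O8 = oxirane oxygen).
Assumption: the (Ra,R,R) antipode of the ligand is taken to deliver the (S)-configured dioxolane of the key step; should a pilot run show the opposite sense, the mirror-image ligand is used with nothing else changed.

Step 1
Reactants: 1 methyl 3-hydroxy-4-iodobenzoate
Product: 2 methyl 4-iodo-3-(triisopropylsilyloxy)benzoate
Conditions: TIPSCl, imidazole, DMF, rt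
Reagents that add atoms: chlorotriisopropylsilane, CC(C)[Si](Cl)(C(C)C)C(C)C
Why: Imidazole-mediated O-silylation of the phenol; the triisopropylsilyl ether is chosen because, unlike smaller aryl silyl ethers, it should withstand the Grignard reagents, carbonate, borohydride and amine bases used later and still fall to fluoride at the end.

Step 2
Reactants: 2 methyl 4-iodo-3-(triisopropylsilyloxy)benzoate
Product: 3 [4-iodo-3-(triisopropylsilyloxy)phenyl]methanol
Conditions: i-Bu2AlH, CH2Cl2, −78 → 0 °C; aq. potassium sodium tartrate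
Reagents that add atoms: none
Why: Hydride reduction of the benzoate ester with i-Bu2AlH should give the benzylic alcohol (C7) and leave the aryl iodide and the aryl silyl ether untouched.

Step 3
Reactants: 3 [4-iodo-3-(triisopropylsilyloxy)phenyl]methanol
Product: 4 tert-butyl{[4-iodo-3-(triisopropylsilyloxy)phenyl]methoxy}dimethylsilane
Conditions: TBSCl, imidazole, DMF, rt
Reagents that add atoms: tert-butylchlorodimethylsilane, CC(C)(C)[Si](C)(C)Cl
Why: Routine silyl ether formation at the primary alcohol; this alkyl silyl ether can later be removed by dilute acid under which the aryl triisopropylsilyl ether persists.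

Step 4
Reactants: 4 tert-butyl{[4-iodo-3-(triisopropylsilyloxy)phenyl]methoxy}dimethylsilane; 5 2-chloro-N-methoxy-N-methylacetamide
Product: 7 1-[4-(tert-butyldimethylsilyloxymethyl)-2-(triisopropylsilyloxy)phenyl]-2-chloroethan-1-one, via arylmagnesium chloride 6 (not isolated)
Conditions: i-PrMgCl·LiCl, THF, −20 °C; then 5, −20 °C → rt; aq. NH4Cl
Reagents that add atoms: none
Why: Iodine–magnesium exchange on the aryl iodide is fast below 0 °C (the iodide is used because an electron-rich bromide exchanges sluggishly, and the arylmagnesium species is not prone to the silyl shift open to an aryllithium), and the Weinreb ketone synthesis stops at the chelated adduct, so the α-chloro ketone forms only on quench.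

Step 5
Reactants: 7 1-[4-(tert-butyldimethylsilyloxymethyl)-2-(triisopropylsilyloxy)phenyl]-2-chloroethan-1-one; 8 vinylmagnesium bromide
Product: 9 rac-2-[4-(tert-butyldimethylsilyloxymethyl)-2-(triisopropylsilyloxy)phenyl]-1-chlorobut-3-en-2-ol
Conditions: THF, −78 °C; aq. NH4Cl at −78 °C
Reagents that add atoms: none
Why: Grignard 1,2-addition to the ketone at −78 °C is much faster than substitution at the chloromethyl group, and a cold quench prevents closure to the vinyl oxirane; C8 is deliberately formed racemic.

Step 6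
Reactants: 9 rac-2-[4-(tert-butyldimethylsilyloxymethyl)-2-(triisopropylsilyloxy)phenyl]-1-chlorobut-3-en-2-ol
Product: 10 rac-4-[4-(tert-butyldimethylsilyloxymethyl)-2-(triisopropylsilyloxy)phenyl]-4-vinyl-1,3-dioxolan-2-one
Conditions: CO2 (1 atm), Cs2CO3, DMF, 40 °C
Reagents that add atoms: carbon dioxide, O=C=O
Why: Carboxylative cyclisation of a halohydrin: the alkoxide takes up CO2 and the carbonate monoester anion displaces chloride in a 5-exo-tet closure, any vinyl oxirane formed on the way being reopened by chloride and drained to the same carbonate.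

Step 7
Reactants: 10 rac-4-[4-(tert-butyldimethylsilyloxymethyl)-2-(triisopropylsilyloxy)phenyl]-4-vinyl-1,3-dioxolan-2-one; 11 formaldehyde
Product: 12 (4S)-4-[4-(tert-butyldimethylsilyloxymethyl)-2-(triisopropylsilyloxy)phenyl]-4-vinyl-1,3-dioxolane
Conditions: Pd2(dba)3·CHCl3 (2.5 mol %), (Ra,R,R)-BINOL phosphoramidite with an N,N-bis[1-(2-methoxyphenyl)ethyl]amino group (10 mol %), 37% aq. CH2O, THF, 40 °C
Reagents that add atoms: none
Why: Zerovalent palladium ionises the tertiary allylic C8–O bond of 10 and the carbonate loses CO2, giving a zwitterionic 1-aryl-1-(oxidomethyl)allyl palladium complex in which C8 is planar, so both enantiomers of 10 converge by π–σ–π interconversion. The C10 alkoxide adds to formaldehyde and the hemiacetal alkoxide attacks the aryl-substituted allyl terminus C8 (not the central allyl carbon and not the CH2 terminus), which forms O10–CH2 and C8–O8. The closest known reaction type is the palladium-catalysed asymmetric decarboxylative [3+2] cycloaddition of 4-substituted 4-vinyl-1,3-dioxolan-2-ones with aldehydes, formaldehyde included. The dioxolane closes in a 5-exo mode with respect to the allyl unit, which should be favoured over seven-membered closure at the unsubstituted terminus. The C8 stereocentre is set by the phosphoramidite on palladium, which selects the enantioface of the allyl terminus in the ring-closing C–O bond formation under Curtin–Hammett conditions. The step needs branched over linear attack and one enantioface over the other; the short tether and the cation-stabilising aryl group at C8 should secure the first and the ligand the second.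

Step 8
Reactants: 12 (4S)-4-[4-(tert-butyldimethylsilyloxymethyl)-2-(triisopropylsilyloxy)phenyl]-4-vinyl-1,3-dioxolane
Product: 14 {(4R)-4-[4-(tert-butyldimethylsilyloxymethyl)-2-(triisopropylsilyloxy)phenyl]-1,3-dioxolan-4-yl}methanol, via aldehyde 13 (not isolated)
Conditions: O3, CH2Cl2/MeOH, −78 °C; then NaBH4, −78 → 0 °C
Reagents that add atoms: ozone, [O-][O+]=O
Why: Ozonolysis with reductive work-up: ozone cleaves the monosubstituted alkene far faster than it attacks the arene, NaBH4 reduces the non-enolisable aldehyde to the C9 alcohol, and C8 is not touched.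

Step 9
Reactants: 14 {(4R)-4-[4-(tert-butyldimethylsilyloxymethyl)-2-(triisopropylsilyloxy)phenyl]-1,3-dioxolan-4-yl}methanol
Product: 15 {(4S)-4-[4-(tert-butyldimethylsilyloxymethyl)-2-(triisopropylsilyloxy)phenyl]-1,3-dioxolan-4-yl}methyl methanesulfonate
Conditions: MsCl, Et3N, CH2Cl2, 0 °C
Reagents that add atoms: methanesulfonyl chloride, CS(=O)(=O)Cl
Why: Mesylation through the sulfene pathway is fast even for this neopentyl-type primary alcohol and marks C9 as the electrophilic arm while O8 and O10 are still locked in the acetal, so the two arms cannot be confused.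

Step 10
Reactants: 15 {(4S)-4-[4-(tert-butyldimethylsilyloxymethyl)-2-(triisopropylsilyloxy)phenyl]-1,3-dioxolan-4-yl}methyl methanesulfonate
Product: 17 (2S)-2,3-dihydroxy-2-[4-(hydroxymethyl)-2-(triisopropylsilyloxy)phenyl]propyl methanesulfonate, via silyl ether diol 16 (not isolated)
Conditions: TMSOTf, 2,2′-bipyridyl, CH2Cl2, 0 °C → rt; H2O; then 1 M aq. HCl, THF, rt
Reagents that add atoms: none
Why: Silyl triflate–bipyridyl cleavage of a methylene acetal: silylation of the less hindered O10 opens the ring to an N-(alkoxymethyl)pyridinium salt on O8 that water hydrolyses with loss of formaldehyde, so the C8–O8 bond is never broken, and the dilute acid that follows removes only the primary benzylic silyl ether, the aryl silyl ether and the mesylate being inert.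

Step 11
Reactants: 17 (2S)-2,3-dihydroxy-2-[4-(hydroxymethyl)-2-(triisopropylsilyloxy)phenyl]propyl methanesulfonate
Product: 18 (2S)-2-hydroxy-3-(methylsulfonyloxy)-2-[4-(2-methylpropanoyloxymethyl)-2-(triisopropylsilyloxy)phenyl]propyl 2-methylpropanoate
Conditions: i-PrCOCl, pyridine, CH2Cl2, 0 °C
Reagents that add atoms: 2-methylpropanoyl chloride, CC(C)C(=O)Cl
Why: Selective O-acylation: the primary hydroxyls at C7 and C10 react with the acid chloride while the hindered tertiary O8–H does not, and placing the C10 ester before ring closure removes the free C10 alkoxide.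

Step 12
Reactants: 18 (2S)-2-hydroxy-3-(methylsulfonyloxy)-2-[4-(2-methylpropanoyloxymethyl)-2-(triisopropylsilyloxy)phenyl]propyl 2-methylpropanoate
Product: 19 {(2R)-2-[4-(2-methylpropanoyloxymethyl)-2-(triisopropylsilyloxy)phenyl]oxiran-2-yl}methyl 2-methylpropanoate
Conditions: DBU, CH2Cl2, 0 °C → rt
Reagents that add atoms: none
Why: Intramolecular Williamson etherification (3-exo-tet) of O8 onto the C9 mesylate under a non-nucleophilic amidine base that spares the esters; only the C9–O bond is broken, so C8 keeps its configuration and its descriptor changes to (R) by priority alone.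

Step 13
Reactants: 19 {(2R)-2-[4-(2-methylpropanoyloxymethyl)-2-(triisopropylsilyloxy)phenyl]oxiran-2-yl}methyl 2-methylpropanoate
Product: 21 5-(2-methylpropanoyloxymethyl)-2-{(2R)-2-[(2-methylpropanoyloxy)methyl]oxiran-2-yl}phenyl (2E)-2-methylbut-2-enoate, via tetrabutylammonium phenoxide 20 (not isolated)
Conditions: (E)-2-methylbut-2-enoic anhydride (3 equiv), Bu4NF (1.1 equiv), THF, −40 → 0 °C
Reagents that add atoms: (2E)-2-methylbut-2-enoic anhydride (tiglic anhydride), C/C=C(\C)C(=O)OC(=O)/C(C)=C/C
Why: Fluoride desilylation of the aryl silyl ether with in situ O-acylation: the phenoxide should be acylated by the anhydride already present faster than it can open the neighbouring oxirane, and the low temperature and absence of acid protect the benzylic epoxide and the esters.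

Compound list
1 | methyl 3-hydroxy-4-iodobenzoate | COC(=O)c1ccc(I)c(O)c1 | starting material
2 | methyl 4-iodo-3-(triisopropylsilyloxy)benzoate | COC(=O)c1ccc(I)c(O[Si](C(C)C)(C(C)C)C(C)C)c1 | intermediate
3 | [4-iodo-3-(triisopropylsilyloxy)phenyl]methanol | OCc1ccc(I)c(O[Si](C(C)C)(C(C)C)C(C)C)c1 | intermediate
4 | tert-butyl{[4-iodo-3-(triisopropylsilyloxy)phenyl]methoxy}dimethylsilane | CC(C)(C)[Si](C)(C)OCc1ccc(I)c(O[Si](C(C)C)(C(C)C)C(C)C)c1 | intermediate
5 | 2-chloro-N-methoxy-N-methylacetamide | CON(C)C(=O)CCl | starting material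
6 | [4-(tert-butyldimethylsilyloxymethyl)-2-(triisopropylsilyloxy)phenyl]magnesium chloride (LiCl complex) | Cl[Mg]c1ccc(CO[Si](C)(C)C(C)(C)C)cc1O[Si](C(C)C)(C(C)C)C(C)C | intermediate (not isolated)
7 | 1-[4-(tert-butyldimethylsilyloxymethyl)-2-(triisopropylsilyloxy)phenyl]-2-chloroethan-1-one | O=C(CCl)c1ccc(CO[Si](C)(C)C(C)(C)C)cc1O[Si](C(C)C)(C(C)C)C(C)C | intermediate
8 | vinylmagnesium bromide | C=C[Mg]Br | starting material
9 | rac-2-[4-(tert-butyldimethylsilyloxymethyl)-2-(triisopropylsilyloxy)phenyl]-1-chlorobut-3-en-2-ol | C=CC(O)(CCl)c1ccc(CO[Si](C)(C)C(C)(C)C)cc1O[Si](C(C)C)(C(C)C)C(C)C | intermediate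
10 | rac-4-[4-(tert-butyldimethylsilyloxymethyl)-2-(triisopropylsilyloxy)phenyl]-4-vinyl-1,3-dioxolan-2-one | C=CC1(c2ccc(CO[Si](C)(C)C(C)(C)C)cc2O[Si](C(C)C)(C(C)C)C(C)C)COC(=O)O1 | intermediate
11 | formaldehyde (used as 37% aqueous solution) | C=O | starting material
12 | (4S)-4-[4-(tert-butyldimethylsilyloxymethyl)-2-(triisopropylsilyloxy)phenyl]-4-vinyl-1,3-dioxolane | CC(C)(C)[Si](C)(C)OCc1ccc([C@]2(COCO2)C=C)c(O[Si](C(C)C)(C(C)C)C(C)C)c1 | intermediate
13 | (4S)-4-[4-(tert-butyldimethylsilyloxymethyl)-2-(triisopropylsilyloxy)phenyl]-1,3-dioxolane-4-carbaldehyde | CC(C)(C)[Si](C)(C)OCc1ccc([C@]2(COCO2)C=O)c(O[Si](C(C)C)(C(C)C)C(C)C)c1 | intermediate (not isolated)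
14 | {(4R)-4-[4-(tert-butyldimethylsilyloxymethyl)-2-(triisopropylsilyloxy)phenyl]-1,3-dioxolan-4-yl}methanol | CC(C)(C)[Si](C)(C)OCc1ccc([C@]2(COCO2)CO)c(O[Si](C(C)C)(C(C)C)C(C)C)c1 | intermediate
15 | {(4S)-4-[4-(tert-butyldimethylsilyloxymethyl)-2-(triisopropylsilyloxy)phenyl]-1,3-dioxolan-4-yl}methyl methanesulfonate | CC(C)(C)[Si](C)(C)OCc1ccc([C@]2(COCO2)COS(C)(=O)=O)c(O[Si](C(C)C)(C(C)C)C(C)C)c1 | intermediate
16 | (2S)-2-[4-(tert-butyldimethylsilyloxymethyl)-2-(triisopropylsilyloxy)phenyl]-2,3-dihydroxypropyl methanesulfonate | CC(C)(C)[Si](C)(C)OCc1ccc([C@](O)(CO)COS(C)(=O)=O)c(O[Si](C(C)C)(C(C)C)C(C)C)c1 | intermediate (not isolated)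
17 | (2S)-2,3-dihydroxy-2-[4-(hydroxymethyl)-2-(triisopropylsilyloxy)phenyl]propyl methanesulfonate | OCc1ccc([C@](O)(CO)COS(C)(=O)=O)c(O[Si](C(C)C)(C(C)C)C(C)C)c1 | intermediate
18 | (2S)-2-hydroxy-3-(methylsulfonyloxy)-2-[4-(2-methylpropanoyloxymethyl)-2-(triisopropylsilyloxy)phenyl]propyl 2-methylpropanoate | CC(C)C(=O)OCc1ccc([C@](O)(COC(=O)C(C)C)COS(C)(=O)=O)c(O[Si](C(C)C)(C(C)C)C(C)C)c1 | intermediate
19 | {(2R)-2-[4-(2-methylpropanoyloxymethyl)-2-(triisopropylsilyloxy)phenyl]oxiran-2-yl}methyl 2-methylpropanoate | CC(C)C(=O)OCc1ccc([C@]2(COC(=O)C(C)C)CO2)c(O[Si](C(C)C)(C(C)C)C(C)C)c1 | intermediate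
20 | tetrabutylammonium 5-(2-methylpropanoyloxymethyl)-2-{(2R)-2-[(2-methylpropanoyloxy)methyl]oxiran-2-yl}phenoxide | CC(C)C(=O)OCc1ccc([C@]2(COC(=O)C(C)C)CO2)c([O-])c1.CCCC[N+](CCCC)(CCCC)CCCC | intermediate (not isolated)
21 | 5-(2-methylpropanoyloxymethyl)-2-{(2R)-2-[(2-methylpropanoyloxy)methyl]oxiran-2-yl}phenyl (2E)-2-methylbut-2-enoate | C/C=C(\C)C(=O)Oc1cc(COC(=O)C(C)C)ccc1[C@]1(COC(=O)C(C)C)CO1 | target

Total step count: 13. Longest linear sequence: 13 steps (1 → 21); all other inputs are commercial.

Steps most likely to fail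

Step 7. The bulky ortho silyloxy group may twist ring A out of conjugation with the allyl unit, so that ionisation slows, ring closure leaks to the unsubstituted allyl terminus, or the ligand discriminates the two faces of C8 poorly. The fallback sets out from 4 and comes back to the route at 19. Iodide 4 is converted into the Grignard reagent 6 as in step 4 and added across the triple bond of propargyl alcohol (as its magnesium alkoxide) under CuI catalysis. This known carbomagnesiation places the aryl group on the internal carbon and should give 2-[4-(tert-butyldimethylsilyloxymethyl)-2-(triisopropylsilyloxy)phenyl]prop-2-en-1-ol F1. Dilute aqueous HCl in THF removes the benzylic silyl group to give the allylic diol 2-[4-(hydroxymethyl)-2-(triisopropylsilyloxy)phenyl]prop-2-en-1-ol F2. Sharpless asymmetric epoxidation (Ti(OiPr)4, L-(+)-diisopropyl tartrate, t-BuOOH, 4 Å sieves, CH2Cl2, −20 °C) should, by the usual face rule for allylic alcohols, give {(2S)-2-[4-(hydroxymethyl)-2-(triisopropylsilyloxy)phenyl]oxiran-2-yl}methanol F3, which has the spatial arrangement at C8 of the target. Isobutyric anhydride, Et3N and catalytic DMAP then acylate both primary hydroxyls and deliver 19.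

Step 10. Opening of the robust methylene acetal may be incomplete, or Lewis-acid ionisation of the benzylic C8–O8 bond may erode the configuration. The fallback sets out from 15 and comes back at 18 without passing through the triol. Dilute aqueous HCl in THF removes the benzylic silyl group from 15 to give {(4S)-4-[4-(hydroxymethyl)-2-(triisopropylsilyloxy)phenyl]-1,3-dioxolan-4-yl}methyl methanesulfonate F4. 2-Methylpropanoyl chloride and pyridine convert it into the benzylic ester 4-[(4S)-4-(methylsulfonyloxymethyl)-1,3-dioxolan-4-yl]-3-(triisopropylsilyloxy)benzyl 2-methylpropanoate F5. 2-Methylpropanoyl chloride with catalytic ZnCl2 then opens the dioxolane by acylation of the less hindered O10 and chloride capture of the oxocarbenium ion on O8, the classical acyl halide cleavage of cyclic formals. This should give (2S)-2-(chloromethoxy)-3-(methylsulfonyloxy)-2-[4-(2-methylpropanoyloxymethyl)-2-(triisopropylsilyloxy)phenyl]propyl 2-methylpropanoate F6. Aqueous NaHCO3 in THF hydrolyses the chloromethyl ether to the hemiformal, which sheds formaldehyde and gives 18.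

Step 6. The carboxylative closure may stall at the vinyl oxirane because chloride displacement next to the quaternary carbon is slow, or the caesium alkoxide may take over or strip the neighbouring aryl silyl group. The fallback sets out from 7 and comes back at 10. KOAc in DMF displaces the chloride of 7 to give 2-[4-(tert-butyldimethylsilyloxymethyl)-2-(triisopropylsilyloxy)phenyl]-2-oxoethyl acetate F7. Excess vinylmagnesium bromide 8 in THF at −78 → 0 °C adds to the ketone and removes the acetyl group, giving rac-2-[4-(tert-butyldimethylsilyloxymethyl)-2-(triisopropylsilyloxy)phenyl]but-3-ene-1,2-diol F8. 1,1′-Carbonyldiimidazole in CH2Cl2 then closes the five-membered carbonate 10 under neutral conditions.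

Further compounds
F1 | step 7 | 2-[4-(tert-butyldimethylsilyloxymethyl)-2-(triisopropylsilyloxy)phenyl]prop-2-en-1-ol | C=C(CO)c1ccc(CO[Si](C)(C)C(C)(C)C)cc1O[Si](C(C)C)(C(C)C)C(C)C
F2 | step 7 | 2-[4-(hydroxymethyl)-2-(triisopropylsilyloxy)phenyl]prop-2-en-1-ol | C=C(CO)c1ccc(CO)cc1O[Si](C(C)C)(C(C)C)C(C)C
F3 | step 7 | {(2S)-2-[4-(hydroxymethyl)-2-(triisopropylsilyloxy)phenyl]oxiran-2-yl}methanol | OCc1ccc([C@]2(CO)CO2)c(O[Si](C(C)C)(C(C)C)C(C)C)c1
F4 | step 10 | {(4S)-4-[4-(hydroxymethyl)-2-(triisopropylsilyloxy)phenyl]-1,3-dioxolan-4-yl}methyl methanesulfonate | OCc1ccc([C@]2(COCO2)COS(C)(=O)=O)c(O[Si](C(C)C)(C(C)C)C(C)C)c1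
F5 | step 10 | 4-[(4S)-4-(methylsulfonyloxymethyl)-1,3-dioxolan-4-yl]-3-(triisopropylsilyloxy)benzyl 2-methylpropanoate | CC(C)C(=O)OCc1ccc([C@]2(COCO2)COS(C)(=O)=O)c(O[Si](C(C)C)(C(C)C)C(C)C)c1
F6 | step 10 | (2S)-2-(chloromethoxy)-3-(methylsulfonyloxy)-2-[4-(2-methylpropanoyloxymethyl)-2-(triisopropylsilyloxy)phenyl]propyl 2-methylpropanoate | CC(C)C(=O)OCc1ccc([C@](OCCl)(COC(=O)C(C)C)COS(C)(=O)=O)c(O[Si](C(C)C)(C(C)C)C(C)C)c1
F7 | step 6 | 2-[4-(tert-butyldimethylsilyloxymethyl)-2-(triisopropylsilyloxy)phenyl]-2-oxoethyl acetate | CC(=O)OCC(=O)c1ccc(CO[Si](C)(C)C(C)(C)C)cc1O[Si](C(C)C)(C(C)C)C(C)C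
F8 | step 6 | rac-2-[4-(tert-butyldimethylsilyloxymethyl)-2-(triisopropylsilyloxy)phenyl]but-3-ene-1,2-diol | C=CC(O)(CO)c1ccc(CO[Si](C)(C)C(C)(C)C)cc1O[Si](C(C)C)(C(C)C)C(C)C
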